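## The problem

Compound 28 is a biflavanoid. Two 7,8,3',4'-oxygenated flavan units are joined by one bond from the sp3 carbon C4 of the upper pyran (ring C) to the aromatic carbon C6' of ring D, and ring D is also the benzo ring of the lower pyran (ring F). The upper unit has three contiguous stereocentres, C2 (R), C3 (R) and C4 (R), with ring B, the C3 hydroxyl and ring D all on one face of ring C. The lower unit has C2' (R), C3' (R) and C4' (S), a 2,3-cis-3,4-trans flavan-3,4-diol. Within each pyran one centre can set the other two (C4 can direct C2 and C3; C4' can direct C3' and C2'), but ring D insulates the two triads from each other, so each needs its own source of absolute configuration. Both 2,3-cis relationships are the less stable ones and cannot be reached by equilibration. Ten phenolic hydroxyls (two catechols, two pyrogallol-type arrays) oxidise easily, and the C4' carbinol (benzylic, para to O7', ortho to O1') ionises under acid and is exposed to hydrogenolysis. C4–H is doubly benzylic between two electron-rich rings, which rules out a late quinone-type benzylic oxidation, so the C4' oxygen must be carried in from an aldehyde. The feature that opens the molecule is ring C itself: O1 and the ortho carbon C4a of ring A are bridged by C2–C3–C4, with ring B on C2 and ring D on C4. That is a chalcone laid across a phenol, and C4a (ortho to O1, para to the C7 oxygen) is the most nucleophilic carbon of that phenol.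

## Retrosynthesis

**28 from 27.** The eight phenolic O–benzyl bonds are cut last. Methyl ethers would need boron halides that ionise C4', and silyl ethers would not survive the base, organolithium and hydride steps. Benzyl ethers are removed by neutral hydrogenolysis, and 27 has only the three secondary hydroxyls free. The forward step must spare the C4'–O bond.

**27 from 25 (via 26), and 25 from 24.** Ring F is cut at O1'–C2', and the C2'–O/C3'–O pair is traced to a (Z)-alkene through a cis-epoxide. The classical route through a chalcone epoxide and a dihydroflavonol is the obvious neighbour, but it gives the 2,3-trans ring and would then need an inversion at C3' next to a C4' ketone. Oxidising C4' after ring closure is excluded by C4–H. Opening a cis-epoxide at C2' with inversion gives 2,3-cis directly. An epoxide delivered syn to the C4' hydroxyl of a (Z)-allylic alcohol gives the 3,4-trans diol. Allylic alcohol 24 carries one stereocentre in the lower half instead of three. The forward steps must give a face-selective, hydroxyl-directed epoxidation and a 6-endo opening that stays stereospecific.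

**24 from 23, and 23 from 20 and 22.** The alkene is taken back to an alkyne, and the C4'–C3' bond is cut to aldehyde 20 and arylacetylene 22. Cutting C3'–C2' instead would leave two stereocentres to be made in one aldol-type step without a controlling element. The alkyne addition makes only C4', and a catalyst can control it; the upper unit is too far away to help or interfere. The forward reaction must deliver the (R) carbinol by catalyst control and a clean cis semi-hydrogenation.

**20 from 19, 18 and 17.** The C8a' oxygen is the one oxygen of ring D that must be released late under non-acidic conditions, so it is a silyl ether in 20. It is singled out from the other benzyl ethers in 18 because it alone is ortho to the formyl group (chelation-controlled debenzylation to 19). The formyl group goes back to the bromine of 17. This keeps uniform benzyl protection and an inert aryl bromide through the key step.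

**17 from 16, 15 and 13.** The C3 hydroxyl is inverted by oxidation and hydride reduction. The trans alcohol 15 comes from hydroboration of enol ether 13, which sets C2 and C3 from C4. Chromene 13 has a single stereocentre.

**13 from 4 and 10 (key disconnection).** The bonds C4–C4a and O1–C2 are cut, so ring C falls into phenol 4 and chalcone 10. The neighbouring cut, C4–C6' (a flavan-4-yl cation arylated by ring D), is the biomimetic one. However, nucleophiles add to 2,3-cis flavan-4-yl cations trans to the C3 oxygen, which gives the wrong C4 epimer, and a 7,8-dioxygenated ring D is a poor nucleophile. The chosen cut gives two achiral halves of similar size. It asks the catalyst for enantioface selection at the chalcone β-carbon and for ortho C-alkylation of the phenol.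

**Fragments.** Chalcone 10 comes from aldehyde 9 and ketone 6 by aldol condensation. Aldehyde 9 comes from 7 by benzylation (8) and bromination. Ketone 6 comes from 5, phenol 4 from 1 via 2 by Dakin oxidation, and alkyne 22 from 21 by one-carbon homologation.

## Roads not taken

**Alternative 1:** The cut is O1–C8a together with the C8–O bond. Lithium 2,2,6,6-tetramethylpiperidide would turn a ring-A chloride into the C8a–C8 aryne. The C2 alkoxide adds at C8a to close ring C, and the C8 aryllithium is trapped with B(OMe)3 and oxidised with H2O2, giving A1.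
- Merits: O1 and the C8 oxygen arrive in one operation from a simply substituted ring A. The 2,3-cis pair is built in the open chain, so no oxidation–reduction detour is needed. Ring D already carries a masked acetyl group for the lower unit.
- Weak points: A1 has a tertiary carbinol at C4, so the C4–H bond must be made afterwards by an ionic reduction whose facial outcome is not secured. A hindered amide base meets many benzylic ether positions. The three-carbon chain with its C2 and C3 centres must be assembled stepwise first.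
- Comparison: this road is better at the 2,3-cis relationship and at late oxygenation of C8. The chosen plan sets against it a convergent, catalytic union of two achiral halves under weakly basic and weakly acidic conditions, with C4 made first and kept as the controlling centre.

**Alternative 2:** The cut is C4'–C4a'. BF3·OEt2 would activate the aldehyde of a ring-D aryl ether, C4a' attacks it, ring F closes and the C4' carbinol forms trans to O3', giving A2.
- Merits: C4' is set by substrate control in exactly the required sense. The C2'/C3' pair comes from open-chain dihydroxylation chemistry. No epoxide, semi-hydrogenation or protecting-group exchange is needed, and A2 is one step from 28.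
- Weak points: the precursor needs the O1'–C2' ether made with defined configuration at an electron-rich benzylic carbon on a hindered phenol, where ionisation erodes stereochemistry. The aldehyde has an epimerisable α-aryloxy centre. BF3 can re-ionise the new C4' carbinol.
- Comparison: for C4' this road is as direct as or more direct than the chosen end game, and it is shorter at the end. The chosen plan avoids substitution at a benzylic carbon by a hindered phenol and derives all three ring-F centres from one catalytic step followed by two stereospecific ones. Alternative 2 also says nothing about the upper unit, which would still need the annulation or an equivalent.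

**Alternative 3:** The cut is O1'–C2' on a lower unit made first. Jacobsen–Katsuki epoxidation of a (Z)-1,3-diarylpropene (chiral Mn(salen)Cl complex, NaOCl), acetate methanolysis and acid let the ring-D phenol open the cis-epoxide at C2', giving A3.
- Merits: cis-disubstituted conjugated alkenes are the best substrates for that epoxidation. The 2,3-cis pair is set catalytically on a small achiral molecule, and the bromine marks the point of attachment for the upper unit.
- Weak points: A3 lacks the C4' oxygen. It would have to come from a benzylic oxidation, which is slow on this ring and, once the upper unit is attached, competes with the doubly benzylic C4–H. If introduced earlier, a labile C4' substituent would have to survive the whole upper-unit sequence.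
- Comparison: the ring-closing event is the one the chosen route also uses for ring F, and Alternative 3 applies it earlier, on a simpler substrate, with a more robust asymmetric step. The chosen plan sets against it that the C4' oxygen is present from the start as the carbinol that directs the epoxidation, so no C–H oxidation is needed.

Key step: step 7

Assumption: the sense of induction in the catalyst-controlled step 15 is taken as written for (R,R)-ProPhenol; if it delivers the opposite face, (S,S)-ProPhenol is used with nothing else changed. The thiourea in step 7, quinidine- or quinine-derived, is chosen so that (4S)-13 is formed.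

## Route

Step 1
Reactants: 1 2,3-dihydroxybenzaldehyde
Product: 2 2,3-bis(benzyloxy)benzaldehyde
Conditions: BnBr, K2CO3, DMF, 60 °C
Reagents that add atoms: benzyl bromide, BrCc1ccccc1
Why: Williamson etherification of both phenols; the aldehyde is inert to carbonate.

Step 2
Reactants: 2 2,3-bis(benzyloxy)benzaldehyde
Product: 4 2,3-bis(benzyloxy)phenol, via 2,3-bis(benzyloxy)phenyl formate 3 (not isolated)
Conditions: m-CPBA, CH2Cl2, 0 °C to rt; then KOH, MeOH, rt
Reagents that add atoms: m-chloroperbenzoic acid, OOC(=O)c1cccc(Cl)c1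
Why: Dakin-type Baeyer–Villiger oxidation; the electron-rich ortho-alkoxyaryl group migrates in preference to hydride, and the formate is cleaved by methanolic base.

Step 3
Reactants: 5 3',4'-dihydroxyacetophenone
Product: 6 1-[3,4-bis(benzyloxy)phenyl]ethanone
Conditions: BnBr, K2CO3, DMF, 60 °C
Reagents that add atoms: benzyl bromide, BrCc1ccccc1
Why: Williamson etherification; carbonate does not enolise the ketone to any useful extent.

Step 4
Reactants: 7 2,3,4-trihydroxybenzaldehyde
Product: 8 2,3,4-tris(benzyloxy)benzaldehyde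
Conditions: BnBr (excess), K2CO3, DMF, 70 °C
Reagents that add atoms: benzyl bromide, BrCc1ccccc1
Why: Williamson etherification; excess reagent and heat are used because the hydrogen-bonded 2-hydroxyl reacts last.

Step 5
Reactants: 8 2,3,4-tris(benzyloxy)benzaldehyde
Product: 9 2,3,4-tris(benzyloxy)-5-bromobenzaldehyde
Conditions: NBS, DMF, rt
Reagents that add atoms: N-bromosuccinimide, O=C1CCC(=O)N1Br
Why: Electrophilic aromatic bromination; C5 is ortho to the 4-benzyloxy group, para to the 2-benzyloxy group and meta to the formyl group, whereas C6 is ortho to the deactivating formyl group.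

Step 6
Reactants: 9 2,3,4-tris(benzyloxy)-5-bromobenzaldehyde; 6 1-[3,4-bis(benzyloxy)phenyl]ethanone
Product: 10 (E)-1-[3,4-bis(benzyloxy)phenyl]-3-[2,3,4-tris(benzyloxy)-5-bromophenyl]prop-2-en-1-one
Conditions: KOH (aq), EtOH–THF, rt
Reagents that add atoms: none
Why: Claisen–Schmidt condensation of a non-enolisable aldehyde with a methyl ketone; elimination from the aldol gives the conjugated (E)-enone.

Step 7
Reactants: 4 2,3-bis(benzyloxy)phenol; 10 (E)-1-[3,4-bis(benzyloxy)phenyl]-3-[2,3,4-tris(benzyloxy)-5-bromophenyl]prop-2-en-1-one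
Product: 13 (4S)-7,8-bis(benzyloxy)-2-[3,4-bis(benzyloxy)phenyl]-4-[2,3,4-tris(benzyloxy)-5-bromophenyl]-4H-chromene, via Friedel–Crafts ketone 11 (not isolated), via chroman-2-ol hemiketal 12 (not isolated)
Conditions: 4 (1.5 equiv), 9-amino-9-deoxy-epi-quinidine- or 9-amino-9-deoxy-epi-quinine-derived N-[3,5-bis(trifluoromethyl)phenyl]thiourea (20 mol %, the pseudoenantiomer that delivers the (4S) product), 4 Å MS, toluene (concentrated), 40 °C; then p-TsOH·H2O (10 mol %), 40 °C
Reagents that add atoms: none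
Why: The thiourea N–H bonds activate the carbonyl of 10 while the quinuclidine nitrogen hydrogen-bonds the hydroxyl of 4, so that the ortho carbon of 4 (future C4a, para to the C7 benzyloxy group) adds to the β-carbon (C4) and tautomerisation restores the arene to give ketone 11. The phenol oxygen then adds to the ketone (6-exo-trig) to give hemiketal 12, and the added acid expels water through the 2-aryl oxocarbenium ion to give enol ether 13; this loss of water closes ring C (bond O1–C2) and pulls the sluggish first stage forward. The closest known reaction type is the organocatalytic enantioselective Friedel–Crafts alkylation–cyclodehydration of naphthols and sesamol-type phenols with enones to 4H-chromenes, and the same catalyst class is known to activate chalcones toward carbon nucleophiles. The only new stereocentre, C4 (S), is set by the catalyst, which exposes one enantioface of the chalcone β-carbon to the bound phenol. The step needs ortho rather than para C-alkylation and C- rather than O-alkylation: holding the hydroxyl on the catalyst base places only the ortho carbon (the single free one) next to the electrophile, and any oxa-Michael adduct reverts. Because the chalcone is electron-rich and unactivated, the reaction is run concentrated with excess 4 and sieves, and the acid is added only after 10 is consumed so that no uncatalysed racemic pathway competes.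

Step 8
Reactants: 13 (4S)-7,8-bis(benzyloxy)-2-[3,4-bis(benzyloxy)phenyl]-4-[2,3,4-tris(benzyloxy)-5-bromophenyl]-4H-chromene
Product: 15 (2R,3S,4S)-7,8-bis(benzyloxy)-2-[3,4-bis(benzyloxy)phenyl]-4-[2,3,4-tris(benzyloxy)-5-bromophenyl]chroman-3-ol, via C3 alkylborane 14 (not isolated)
Conditions: BH3·THF, THF, 0 °C to rt; then NaOH (aq), H2O2, 0 °C to rt
Reagents that add atoms: hydrogen peroxide, OO
Why: Hydroboration–oxidation of the enol ether; boron goes to C3 (β to O1, the less substituted carbon) and adds syn with hydrogen on the face opposite the pseudo-axial C4 aryl group, and oxidation proceeds with retention, so C2 (R) and C3 (S) are set from C4 (rings B and D cis, hydroxyl trans to both).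

Step 9
Reactants: 15 (2R,3S,4S)-7,8-bis(benzyloxy)-2-[3,4-bis(benzyloxy)phenyl]-4-[2,3,4-tris(benzyloxy)-5-bromophenyl]chroman-3-ol
Product: 16 (2R,4S)-7,8-bis(benzyloxy)-2-[3,4-bis(benzyloxy)phenyl]-4-[2,3,4-tris(benzyloxy)-5-bromophenyl]chroman-3-one
Conditions: Dess–Martin periodinane, CH2Cl2, 0 °C to rt
Reagents that add atoms: none
Why: Dess–Martin oxidation under near-neutral conditions, chosen so that the two benzylic α-centres are not epimerised.

Step 10
Reactants: 16 (2R,4S)-7,8-bis(benzyloxy)-2-[3,4-bis(benzyloxy)phenyl]-4-[2,3,4-tris(benzyloxy)-5-bromophenyl]chroman-3-one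
Product: 17 (2R,3R,4S)-7,8-bis(benzyloxy)-2-[3,4-bis(benzyloxy)phenyl]-4-[2,3,4-tris(benzyloxy)-5-bromophenyl]chroman-3-ol
Conditions: LiBH(s-Bu)3, THF, −78 °C; aq NH4Cl
Reagents that add atoms: none
Why: Bulky-hydride reduction, the known way from 2,3-trans to 2,3-cis flavan-3-ols; hydride approaches the face opposite the two cis aryl groups and leaves the hydroxyl axial and cis to both, setting C3 (R).

Step 11
Reactants: 17 (2R,3R,4S)-7,8-bis(benzyloxy)-2-[3,4-bis(benzyloxy)phenyl]-4-[2,3,4-tris(benzyloxy)-5-bromophenyl]chroman-3-ol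
Product: 18 2,3,4-tris(benzyloxy)-5-{(2R,3R,4S)-7,8-bis(benzyloxy)-2-[3,4-bis(benzyloxy)phenyl]-3-hydroxychroman-4-yl}benzaldehyde
Conditions: n-BuLi (2.2 equiv), THF, −78 °C; DMF, −78 °C to 0 °C; aq NH4Cl
Reagents that add atoms: N,N-dimethylformamide, CN(C)C=O
Why: Bromine–lithium exchange (the first equivalent is consumed by the hydroxyl) is faster at −78 °C than benzylic or C4 deprotonation, and the aryllithium is formylated by DMF.

Step 12
Reactants: 18 2,3,4-tris(benzyloxy)-5-{(2R,3R,4S)-7,8-bis(benzyloxy)-2-[3,4-bis(benzyloxy)phenyl]-3-hydroxychroman-4-yl}benzaldehyde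
Product: 19 3,4-bis(benzyloxy)-5-{(2R,3R,4S)-7,8-bis(benzyloxy)-2-[3,4-bis(benzyloxy)phenyl]-3-hydroxychroman-4-yl}-2-hydroxybenzaldehyde
Conditions: MgBr2·OEt2, toluene–Et2O, rt to 50 °C; then 1 M HCl
Reagents that add atoms: none
Why: Chelation-controlled debenzylation; magnesium bridges the formyl oxygen and the ortho ether oxygen and bromide removes that benzyl group only, the other eight benzyl ethers having no ortho carbonyl.

Step 13
Reactants: 19 3,4-bis(benzyloxy)-5-{(2R,3R,4S)-7,8-bis(benzyloxy)-2-[3,4-bis(benzyloxy)phenyl]-3-hydroxychroman-4-yl}-2-hydroxybenzaldehyde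
Product: 20 3,4-bis(benzyloxy)-5-{(2R,3R,4S)-7,8-bis(benzyloxy)-2-[3,4-bis(benzyloxy)phenyl]-3-hydroxychroman-4-yl}-2-[(tert-butyldimethylsilyl)oxy]benzaldehyde
Conditions: TBSCl (1.2 equiv), imidazole, CH2Cl2, 0 °C to rt
Reagents that add atoms: tert-butyldimethylsilyl chloride, CC(C)(C)[Si](C)(C)Cl
Why: Silylation of the phenol; the hindered axial C3 hydroxyl is far slower and stays free.

Step 14
Reactants: 21 3,4-bis(benzyloxy)benzaldehyde
Product: 22 1,2-bis(benzyloxy)-4-ethynylbenzene
Conditions: dimethyl (1-diazo-2-oxopropyl)phosphonate, K2CO3, MeOH, rt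
Reagents that add atoms: dimethyl (1-diazo-2-oxopropyl)phosphonate, COP(=O)(OC)C(=[N+]=[N-])C(C)=O
Why: Ohira–Bestmann (Seyferth–Gilbert) homologation, reliable for electron-rich aryl aldehydes.

Step 15
Reactants: 20 3,4-bis(benzyloxy)-5-{(2R,3R,4S)-7,8-bis(benzyloxy)-2-[3,4-bis(benzyloxy)phenyl]-3-hydroxychroman-4-yl}-2-[(tert-butyldimethylsilyl)oxy]benzaldehyde; 22 1,2-bis(benzyloxy)-4-ethynylbenzene
Product: 23 (1R)-1-{3,4-bis(benzyloxy)-5-[(2R,3R,4S)-7,8-bis(benzyloxy)-2-[3,4-bis(benzyloxy)phenyl]-3-hydroxychroman-4-yl]-2-[(tert-butyldimethylsilyl)oxy]phenyl}-3-[3,4-bis(benzyloxy)phenyl]prop-2-yn-1-ol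
Conditions: 22 (3 equiv), Me2Zn (3.5 equiv), (R,R)-ProPhenol [2,6-bis{[(R)-2-(hydroxydiphenylmethyl)pyrrolidin-1-yl]methyl}-4-methylphenol] (20 mol %), Ph3P=O (40 mol %), toluene, 0 °C to rt; aq NH4Cl
Reagents that add atoms: none
Why: Catalytic asymmetric alkynylation of an aryl aldehyde by an alkynylzinc held on a dinuclear zinc–aminoalcohol catalyst; the catalyst alone sets C4' (R), the upper unit being too remote to matter, and one extra equivalent of Me2Zn covers the free C3 hydroxyl.

Step 16
Reactants: 23 (1R)-1-{3,4-bis(benzyloxy)-5-[(2R,3R,4S)-7,8-bis(benzyloxy)-2-[3,4-bis(benzyloxy)phenyl]-3-hydroxychroman-4-yl]-2-[(tert-butyldimethylsilyl)oxy]phenyl}-3-[3,4-bis(benzyloxy)phenyl]prop-2-yn-1-ol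
Product: 24 (1R,2Z)-1-{3,4-bis(benzyloxy)-5-[(2R,3R,4S)-7,8-bis(benzyloxy)-2-[3,4-bis(benzyloxy)phenyl]-3-hydroxychroman-4-yl]-2-[(tert-butyldimethylsilyl)oxy]phenyl}-3-[3,4-bis(benzyloxy)phenyl]prop-2-en-1-ol
Conditions: H2 (1 atm), Pd/CaCO3 poisoned with Pb(OAc)2, quinoline, EtOAc, rt
Reagents that add atoms: none
Why: Lindlar semi-hydrogenation; syn delivery of hydrogen gives the (Z)-alkene, and the poisoned catalyst leaves benzyl ethers and the benzylic carbinol alone.

Step 17
Reactants: 24 (1R,2Z)-1-{3,4-bis(benzyloxy)-5-[(2R,3R,4S)-7,8-bis(benzyloxy)-2-[3,4-bis(benzyloxy)phenyl]-3-hydroxychroman-4-yl]-2-[(tert-butyldimethylsilyl)oxy]phenyl}-3-[3,4-bis(benzyloxy)phenyl]prop-2-en-1-ol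
Product: 25 (S)-{3,4-bis(benzyloxy)-5-[(2R,3R,4S)-7,8-bis(benzyloxy)-2-[3,4-bis(benzyloxy)phenyl]-3-hydroxychroman-4-yl]-2-[(tert-butyldimethylsilyl)oxy]phenyl}{(2R,3S)-3-[3,4-bis(benzyloxy)phenyl]oxiran-2-yl}methanol
Conditions: m-CPBA, NaHCO3, CH2Cl2, −20 to 0 °C
Reagents that add atoms: m-chloroperbenzoic acid, OOC(=O)c1cccc(Cl)c1
Why: Hydroxyl-directed peracid epoxidation of a (Z)-allylic alcohol; allylic 1,3-strain holds the carbinol hydrogen in the alkene plane, so the hydrogen-bonded peracid reaches one face only and gives the threo cis-epoxy alcohol, fixing C3' (R) from C4', while the buffer protects the electron-rich aryl epoxide.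

Step 18
Reactants: 25 (S)-{3,4-bis(benzyloxy)-5-[(2R,3R,4S)-7,8-bis(benzyloxy)-2-[3,4-bis(benzyloxy)phenyl]-3-hydroxychroman-4-yl]-2-[(tert-butyldimethylsilyl)oxy]phenyl}{(2R,3S)-3-[3,4-bis(benzyloxy)phenyl]oxiran-2-yl}methanol
Product: 27 (2R,3R,4S)-7,8-bis(benzyloxy)-2-[3,4-bis(benzyloxy)phenyl]-6-{(2R,3R,4S)-7,8-bis(benzyloxy)-2-[3,4-bis(benzyloxy)phenyl]-3-hydroxychroman-4-yl}chroman-3,4-diol, via free-phenol epoxy alcohol 26 (not isolated)
Conditions: TBAF, AcOH, THF, 0 °C; then PPTS (10 mol %), CH2Cl2, 0 °C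
Reagents that add atoms: none
Why: Buffered fluoride desilylation followed by acid-promoted 6-endo epoxide opening by the phenol at the benzylic carbon C2' with inversion, which closes ring F and gives C2' (R) cis to the C3' hydroxyl; the threo epoxy alcohol translates into the 3,4-trans diol, and 6-endo is preferred over 5-exo because ring E stabilises charge at C2'.

Step 19
Reactants: 27 (2R,3R,4S)-7,8-bis(benzyloxy)-2-[3,4-bis(benzyloxy)phenyl]-6-{(2R,3R,4S)-7,8-bis(benzyloxy)-2-[3,4-bis(benzyloxy)phenyl]-3-hydroxychroman-4-yl}chroman-3,4-diol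
Product: 28 (2R,3R,4S)-2-(3,4-dihydroxyphenyl)-6-[(2R,3R,4R)-2-(3,4-dihydroxyphenyl)-3,7,8-trihydroxychroman-4-yl]chroman-3,4,7,8-tetrol
Conditions: H2 (1 atm), Pd(OH)2/C, THF–MeOH, rt; stopped when the benzyl ethers are consumed
Reagents that add atoms: none
Why: Neutral hydrogenolysis of the eight aryl benzyl ethers, as used for benzylated oligomeric flavan-3-ols; aryl benzyl ethers cleave much faster than the secondary benzylic C–O bonds of the pyran rings and the C4' carbinol. The C4 descriptor changes from S to R only because the priorities change on debenzylation.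

## Compound list

1 | 2,3-dihydroxybenzaldehyde | O=Cc1cccc(O)c1O | starting material
2 | 2,3-bis(benzyloxy)benzaldehyde | O=Cc1cccc(OCc2ccccc2)c1OCc1ccccc1 | intermediate
3 | 2,3-bis(benzyloxy)phenyl formate | O=COc1cccc(OCc2ccccc2)c1OCc1ccccc1 | intermediate
4 | 2,3-bis(benzyloxy)phenol | Oc1cccc(OCc2ccccc2)c1OCc1ccccc1 | intermediate
5 | 3',4'-dihydroxyacetophenone | CC(=O)c1ccc(O)c(O)c1 | starting material
6 | 1-[3,4-bis(benzyloxy)phenyl]ethanone | CC(=O)c1ccc(OCc2ccccc2)c(OCc2ccccc2)c1 | intermediate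
7 | 2,3,4-trihydroxybenzaldehyde | O=Cc1ccc(O)c(O)c1O | starting material
8 | 2,3,4-tris(benzyloxy)benzaldehyde | O=Cc1ccc(OCc2ccccc2)c(OCc2ccccc2)c1OCc1ccccc1 | intermediate
9 | 2,3,4-tris(benzyloxy)-5-bromobenzaldehyde | O=Cc1cc(Br)c(OCc2ccccc2)c(OCc2ccccc2)c1OCc1ccccc1 | intermediate
10 | (E)-1-[3,4-bis(benzyloxy)phenyl]-3-[2,3,4-tris(benzyloxy)-5-bromophenyl]prop-2-en-1-one | O=C(/C=C/c1cc(Br)c(OCc9ccccc9)c(OCc9ccccc9)c1OCc9ccccc9)c1ccc(OCc9ccccc9)c(OCc9ccccc9)c1 | intermediate
11 | (3S)-3-[3,4-bis(benzyloxy)-2-hydroxyphenyl]-1-[3,4-bis(benzyloxy)phenyl]-3-[2,3,4-tris(benzyloxy)-5-bromophenyl]propan-1-one | Oc1c(OCc9ccccc9)c(OCc9ccccc9)ccc1[C@@H](c1cc(Br)c(OCc9ccccc9)c(OCc9ccccc9)c1OCc9ccccc9)CC(=O)c1ccc(OCc9ccccc9)c(OCc9ccccc9)c1 | intermediate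
12 | (4S)-7,8-bis(benzyloxy)-2-[3,4-bis(benzyloxy)phenyl]-4-[2,3,4-tris(benzyloxy)-5-bromophenyl]chroman-2-ol (both C2 epimers) | O1c2c(OCc9ccccc9)c(OCc9ccccc9)ccc2[C@@H](c2cc(Br)c(OCc9ccccc9)c(OCc9ccccc9)c2OCc9ccccc9)CC1(O)c1ccc(OCc9ccccc9)c(OCc9ccccc9)c1 | intermediate
13 | (4S)-7,8-bis(benzyloxy)-2-[3,4-bis(benzyloxy)phenyl]-4-[2,3,4-tris(benzyloxy)-5-bromophenyl]-4H-chromene | O1c2c(OCc9ccccc9)c(OCc9ccccc9)ccc2[C@@H](c2cc(Br)c(OCc9ccccc9)c(OCc9ccccc9)c2OCc9ccccc9)C=C1c1ccc(OCc9ccccc9)c(OCc9ccccc9)c1 | intermediate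
14 | {7,8-bis(benzyloxy)-2-[3,4-bis(benzyloxy)phenyl]-4-[2,3,4-tris(benzyloxy)-5-bromophenyl]chroman-3-yl}borane (rings B and D cis, boron trans to both, configuration as in 15) | O1c2c(OCc9ccccc9)c(OCc9ccccc9)ccc2[C@@H](c2cc(Br)c(OCc9ccccc9)c(OCc9ccccc9)c2OCc9ccccc9)[C@H](B)[C@H]1c1ccc(OCc9ccccc9)c(OCc9ccccc9)c1 | intermediate
15 | (2R,3S,4S)-7,8-bis(benzyloxy)-2-[3,4-bis(benzyloxy)phenyl]-4-[2,3,4-tris(benzyloxy)-5-bromophenyl]chroman-3-ol | O1c2c(OCc9ccccc9)c(OCc9ccccc9)ccc2[C@@H](c2cc(Br)c(OCc9ccccc9)c(OCc9ccccc9)c2OCc9ccccc9)[C@H](O)[C@H]1c1ccc(OCc9ccccc9)c(OCc9ccccc9)c1 | intermediate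
16 | (2R,4S)-7,8-bis(benzyloxy)-2-[3,4-bis(benzyloxy)phenyl]-4-[2,3,4-tris(benzyloxy)-5-bromophenyl]chroman-3-one | O1c2c(OCc9ccccc9)c(OCc9ccccc9)ccc2[C@@H](c2cc(Br)c(OCc9ccccc9)c(OCc9ccccc9)c2OCc9ccccc9)C(=O)[C@H]1c1ccc(OCc9ccccc9)c(OCc9ccccc9)c1 | intermediate
17 | (2R,3R,4S)-7,8-bis(benzyloxy)-2-[3,4-bis(benzyloxy)phenyl]-4-[2,3,4-tris(benzyloxy)-5-bromophenyl]chroman-3-ol | O1c2c(OCc9ccccc9)c(OCc9ccccc9)ccc2[C@@H](c2cc(Br)c(OCc9ccccc9)c(OCc9ccccc9)c2OCc9ccccc9)[C@@H](O)[C@H]1c1ccc(OCc9ccccc9)c(OCc9ccccc9)c1 | intermediate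
18 | 2,3,4-tris(benzyloxy)-5-{(2R,3R,4S)-7,8-bis(benzyloxy)-2-[3,4-bis(benzyloxy)phenyl]-3-hydroxychroman-4-yl}benzaldehyde | O1c2c(OCc9ccccc9)c(OCc9ccccc9)ccc2[C@@H](c2cc(C=O)c(OCc9ccccc9)c(OCc9ccccc9)c2OCc9ccccc9)[C@@H](O)[C@H]1c1ccc(OCc9ccccc9)c(OCc9ccccc9)c1 | intermediate
19 | 3,4-bis(benzyloxy)-5-{(2R,3R,4S)-7,8-bis(benzyloxy)-2-[3,4-bis(benzyloxy)phenyl]-3-hydroxychroman-4-yl}-2-hydroxybenzaldehyde | O1c2c(OCc9ccccc9)c(OCc9ccccc9)ccc2[C@@H](c2cc(C=O)c(O)c(OCc9ccccc9)c2OCc9ccccc9)[C@@H](O)[C@H]1c1ccc(OCc9ccccc9)c(OCc9ccccc9)c1 | intermediate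
20 | 3,4-bis(benzyloxy)-5-{(2R,3R,4S)-7,8-bis(benzyloxy)-2-[3,4-bis(benzyloxy)phenyl]-3-hydroxychroman-4-yl}-2-[(tert-butyldimethylsilyl)oxy]benzaldehyde | O1c2c(OCc9ccccc9)c(OCc9ccccc9)ccc2[C@@H](c2cc(C=O)c(O[Si](C)(C)C(C)(C)C)c(OCc9ccccc9)c2OCc9ccccc9)[C@@H](O)[C@H]1c1ccc(OCc9ccccc9)c(OCc9ccccc9)c1 | intermediate
21 | 3,4-bis(benzyloxy)benzaldehyde | O=Cc1ccc(OCc2ccccc2)c(OCc2ccccc2)c1 | starting material
22 | 1,2-bis(benzyloxy)-4-ethynylbenzene | C#Cc1ccc(OCc2ccccc2)c(OCc2ccccc2)c1 | intermediate
23 | (1R)-1-{3,4-bis(benzyloxy)-5-[(2R,3R,4S)-7,8-bis(benzyloxy)-2-[3,4-bis(benzyloxy)phenyl]-3-hydroxychroman-4-yl]-2-[(tert-butyldimethylsilyl)oxy]phenyl}-3-[3,4-bis(benzyloxy)phenyl]prop-2-yn-1-ol | O1c2c(OCc9ccccc9)c(OCc9ccccc9)ccc2[C@@H](c2cc([C@H](O)C#Cc3ccc(OCc9ccccc9)c(OCc9ccccc9)c3)c(O[Si](C)(C)C(C)(C)C)c(OCc9ccccc9)c2OCc9ccccc9)[C@@H](O)[C@H]1c1ccc(OCc9ccccc9)c(OCc9ccccc9)c1 | intermediate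
24 | (1R,2Z)-1-{3,4-bis(benzyloxy)-5-[(2R,3R,4S)-7,8-bis(benzyloxy)-2-[3,4-bis(benzyloxy)phenyl]-3-hydroxychroman-4-yl]-2-[(tert-butyldimethylsilyl)oxy]phenyl}-3-[3,4-bis(benzyloxy)phenyl]prop-2-en-1-ol | O1c2c(OCc9ccccc9)c(OCc9ccccc9)ccc2[C@@H](c2cc([C@H](O)/C=C\c3ccc(OCc9ccccc9)c(OCc9ccccc9)c3)c(O[Si](C)(C)C(C)(C)C)c(OCc9ccccc9)c2OCc9ccccc9)[C@@H](O)[C@H]1c1ccc(OCc9ccccc9)c(OCc9ccccc9)c1 | intermediate
25 | (S)-{3,4-bis(benzyloxy)-5-[(2R,3R,4S)-7,8-bis(benzyloxy)-2-[3,4-bis(benzyloxy)phenyl]-3-hydroxychroman-4-yl]-2-[(tert-butyldimethylsilyl)oxy]phenyl}{(2R,3S)-3-[3,4-bis(benzyloxy)phenyl]oxiran-2-yl}methanol | O1c2c(OCc9ccccc9)c(OCc9ccccc9)ccc2[C@@H](c2cc([C@H](O)[C@H]4O[C@H]4c3ccc(OCc9ccccc9)c(OCc9ccccc9)c3)c(O[Si](C)(C)C(C)(C)C)c(OCc9ccccc9)c2OCc9ccccc9)[C@@H](O)[C@H]1c1ccc(OCc9ccccc9)c(OCc9ccccc9)c1 | intermediate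
26 | (S)-{3,4-bis(benzyloxy)-5-[(2R,3R,4S)-7,8-bis(benzyloxy)-2-[3,4-bis(benzyloxy)phenyl]-3-hydroxychroman-4-yl]-2-hydroxyphenyl}{(2R,3S)-3-[3,4-bis(benzyloxy)phenyl]oxiran-2-yl}methanol | O1c2c(OCc9ccccc9)c(OCc9ccccc9)ccc2[C@@H](c2cc([C@H](O)[C@H]4O[C@H]4c3ccc(OCc9ccccc9)c(OCc9ccccc9)c3)c(O)c(OCc9ccccc9)c2OCc9ccccc9)[C@@H](O)[C@H]1c1ccc(OCc9ccccc9)c(OCc9ccccc9)c1 | intermediate
27 | (2R,3R,4S)-7,8-bis(benzyloxy)-2-[3,4-bis(benzyloxy)phenyl]-6-{(2R,3R,4S)-7,8-bis(benzyloxy)-2-[3,4-bis(benzyloxy)phenyl]-3-hydroxychroman-4-yl}chroman-3,4-diol | O1c2c(OCc9ccccc9)c(OCc9ccccc9)ccc2[C@@H](c2cc3c(c(OCc9ccccc9)c2OCc9ccccc9)O[C@H](c4ccc(OCc9ccccc9)c(OCc9ccccc9)c4)[C@H](O)[C@H]3O)[C@@H](O)[C@H]1c1ccc(OCc9ccccc9)c(OCc9ccccc9)c1 | intermediate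
28 | (2R,3R,4S)-2-(3,4-dihydroxyphenyl)-6-[(2R,3R,4R)-2-(3,4-dihydroxyphenyl)-3,7,8-trihydroxychroman-4-yl]chroman-3,4,7,8-tetrol | Oc1ccc([C@H]2Oc3c(ccc(O)c3O)[C@@H](c3cc4c(c(O)c3O)O[C@H](c3ccc(O)c(O)c3)[C@H](O)[C@H]4O)[C@H]2O)cc1O | target

## Step count and least certain steps

Total: 19 steps. Longest linear sequence: 15 steps (steps 4–13 and 15–19, from 7).

**Step 7 (key step).** The electron-rich, unactivated chalcone may react too slowly. The likely failures are incomplete conversion, an acid-catalysed racemic pathway once the dehydrating acid is present, para C-alkylation when the phenol escapes the catalyst, and erosion of enantiomeric purity through reversibility. A squaramide analogue of the catalyst, in the pseudoenantiomer that leads to (4S)-13, is the first variation. Fallback with a different C–C bond-forming event: setting out from 4, ortho-selective bromination (NBS, catalytic i-Pr2NH, CH2Cl2) would give 2,3-bis(benzyloxy)-6-bromophenol F1. Bromine–lithium exchange on its lithium phenoxide (n-BuLi, 2.2 equiv), B(OMe)3 and hydrolysis would give [3,4-bis(benzyloxy)-2-hydroxyphenyl]boronic acid F2. Hayashi–Miyaura asymmetric 1,4-addition of F2 to 10 ([RhCl(C2H4)2]2, (R)-BINAP, KOH, dioxane–water) would give ketone 11, where the route is rejoined; acid dehydration then gives 13.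

**Step 18.** The aryl epoxide may be lost before the phenol reaches it. Possible causes are epoxide migration or 5-exo closure under the basic fluoride conditions, opening by external nucleophiles, or ionisation at C2' so that inversion is no longer clean and the 2',3'-trans ring forms. Fallback that couples ring closure to epoxidation: setting out from 24, buffered desilylation (TBAF, AcOH) would give (1R,2Z)-1-{3,4-bis(benzyloxy)-5-[(2R,3R,4S)-7,8-bis(benzyloxy)-2-[3,4-bis(benzyloxy)phenyl]-3-hydroxychroman-4-yl]-2-hydroxyphenyl}-3-[3,4-bis(benzyloxy)phenyl]prop-2-en-1-ol F5. Epoxidation of F5 (m-CPBA, NaHCO3, CH2Cl2, −20 °C) would let the ortho phenol capture the epoxide as it forms under weakly acidic, non-basic conditions, giving 27 directly.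

**Step 19.** Hydrogenolytic loss of the C4' hydroxyl may compete once the 7'-phenol is free, because the carbinol then behaves as a para-hydroxybenzyl alcohol. Fallback that shields the carbinol: setting out from 27, silylation of the three secondary hydroxyls (TBSOTf, 2,6-lutidine) would give the tris(tert-butyldimethylsilyl) ether of 27 F6. Hydrogenolysis in EtOAc–THF (Pd(OH)2/C) would give the tris(tert-butyldimethylsilyl) ether of 28 F7, and HF·pyridine in THF would release 28.

**Step 15.** The hindered ortho-silyloxy aldehyde may give low conversion or poor facial selectivity. Fallback by reduction instead of addition: setting out from 20, addition of the lithium acetylide of 22 (excess, THF, −78 °C) would give the C1-epimeric propargylic alcohols F3. MnO2 in CH2Cl2 would oxidise only this activated carbinol to 1-{3,4-bis(benzyloxy)-5-[(2R,3R,4S)-7,8-bis(benzyloxy)-2-[3,4-bis(benzyloxy)phenyl]-3-hydroxychroman-4-yl]-2-[(tert-butyldimethylsilyl)oxy]phenyl}-3-[3,4-bis(benzyloxy)phenyl]prop-2-yn-1-one F4. Noyori transfer hydrogenation (RuCl[(S,S)-TsDPEN](p-cymene), HCO2H–Et3N) or Corey–Bakshi–Shibata reduction would return 23.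

## Further compounds

F1 | step 7 | 2,3-bis(benzyloxy)-6-bromophenol | Oc1c(Br)ccc(OCc2ccccc2)c1OCc1ccccc1
F2 | step 7 | [3,4-bis(benzyloxy)-2-hydroxyphenyl]boronic acid | OB(O)c1ccc(OCc2ccccc2)c(OCc2ccccc2)c1O
F3 | step 15 | 1-{3,4-bis(benzyloxy)-5-[(2R,3R,4S)-7,8-bis(benzyloxy)-2-[3,4-bis(benzyloxy)phenyl]-3-hydroxychroman-4-yl]-2-[(tert-butyldimethylsilyl)oxy]phenyl}-3-[3,4-bis(benzyloxy)phenyl]prop-2-yn-1-ol (both C1 epimers) | O1c2c(OCc9ccccc9)c(OCc9ccccc9)ccc2[C@@H](c2cc(C(O)C#Cc3ccc(OCc9ccccc9)c(OCc9ccccc9)c3)c(O[Si](C)(C)C(C)(C)C)c(OCc9ccccc9)c2OCc9ccccc9)[C@@H](O)[C@H]1c1ccc(OCc9ccccc9)c(OCc9ccccc9)c1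
F4 | step 15 | 1-{3,4-bis(benzyloxy)-5-[(2R,3R,4S)-7,8-bis(benzyloxy)-2-[3,4-bis(benzyloxy)phenyl]-3-hydroxychroman-4-yl]-2-[(tert-butyldimethylsilyl)oxy]phenyl}-3-[3,4-bis(benzyloxy)phenyl]prop-2-yn-1-one | O1c2c(OCc9ccccc9)c(OCc9ccccc9)ccc2[C@@H](c2cc(C(=O)C#Cc3ccc(OCc9ccccc9)c(OCc9ccccc9)c3)c(O[Si](C)(C)C(C)(C)C)c(OCc9ccccc9)c2OCc9ccccc9)[C@@H](O)[C@H]1c1ccc(OCc9ccccc9)c(OCc9ccccc9)c1
F5 | step 18 | (1R,2Z)-1-{3,4-bis(benzyloxy)-5-[(2R,3R,4S)-7,8-bis(benzyloxy)-2-[3,4-bis(benzyloxy)phenyl]-3-hydroxychroman-4-yl]-2-hydroxyphenyl}-3-[3,4-bis(benzyloxy)phenyl]prop-2-en-1-ol | O1c2c(OCc9ccccc9)c(OCc9ccccc9)ccc2[C@@H](c2cc([C@H](O)/C=C\c3ccc(OCc9ccccc9)c(OCc9ccccc9)c3)c(O)c(OCc9ccccc9)c2OCc9ccccc9)[C@@H](O)[C@H]1c1ccc(OCc9ccccc9)c(OCc9ccccc9)c1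
F6 | step 19 | tris(tert-butyldimethylsilyl) ether of 27 (silyl groups on O3, O3' and O4') | O1c2c(OCc9ccccc9)c(OCc9ccccc9)ccc2[C@@H](c2cc3c(c(OCc9ccccc9)c2OCc9ccccc9)O[C@H](c4ccc(OCc9ccccc9)c(OCc9ccccc9)c4)[C@H](O[Si](C)(C)C(C)(C)C)[C@H]3O[Si](C)(C)C(C)(C)C)[C@@H](O[Si](C)(C)C(C)(C)C)[C@H]1c1ccc(OCc9ccccc9)c(OCc9ccccc9)c1
F7 | step 19 | tris(tert-butyldimethylsilyl) ether of 28 (silyl groups on O3, O3' and O4', all phenols free) | O1c2c(O)c(O)ccc2[C@@H](c2cc3c(c(O)c2O)O[C@H](c4ccc(O)c(O)c4)[C@H](O[Si](C)(C)C(C)(C)C)[C@H]3O[Si](C)(C)C(C)(C)C)[C@@H](O[Si](C)(C)C(C)(C)C)[C@H]1c1ccc(O)c(O)c1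
A1 | alternative 1 | 2,3-cis-3,7-bis(benzyloxy)-2-[3,4-bis(benzyloxy)phenyl]-4-[2,3,4-tris(benzyloxy)-5-(2-methyl-1,3-dioxolan-2-yl)phenyl]chroman-4,8-diol | O2c3c(O)c(OCc9ccccc9)ccc3C(O)(c3cc(C4(C)OCCO4)c(OCc9ccccc9)c(OCc9ccccc9)c3OCc9ccccc9)[C@@H](OCc9ccccc9)[C@H]2c8ccc(OCc9ccccc9)c(OCc9ccccc9)c8
A2 | alternative 2 | deca-O-benzyl ether of 28 with only the C4' hydroxyl free (benzyl on O3, O3' and the eight phenolic oxygens) | O2c3c(OCc9ccccc9)c(OCc9ccccc9)ccc3[C@@H](c3cc4c(c(OCc9ccccc9)c3OCc9ccccc9)O[C@H](c8ccc(OCc9ccccc9)c(OCc9ccccc9)c8)[C@H](OCc9ccccc9)[C@H]4O)[C@@H](OCc9ccccc9)[C@H]2c8ccc(OCc9ccccc9)c(OCc9ccccc9)c8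
A3 | alternative 3 | (2R,3R)-7,8-bis(benzyloxy)-2-[3,4-bis(benzyloxy)phenyl]-6-bromochroman-3-ol | Brc3cc4c(c(OCc9ccccc9)c3OCc9ccccc9)O[C@H](c8ccc(OCc9ccccc9)c(OCc9ccccc9)c8)[C@H](O)C4
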